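**Plan**
- Retrosynthesis: the O–Si–O tether is cut last (the target is the free diol of a cyclic silylene ether), then C13=C14 by metathesis, then the two Si–O bonds. This leaves a decalin allylic alcohol and a butenolide homoallylic alcohol.
- Enabling feature: the oxygen of the C13 hydroxymethyl group and the C16 carbinol oxygen lie on the same side of the C13=C14 alkene. One silicon atom can therefore tie them into an eight-membered 1,3-dioxa-2-silacyclooct-5-ene ring (Si, O, CH2, C13, C14, C15, C16, O), which can only contain a cis alkene.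
- Decalin half: C12–C13 is cut (copper-catalysed carbomagnesiation of propargyl alcohol) back to a C12 bromide from (+)-sclareolide, whose lactone is opened with dehydration to the C8=C9 alkene.
- Butenolide half: C15–C16 is cut (allylboration of furan-3-carbaldehyde). The furan is oxidised to the butenolide before the halves meet, so singlet oxygen never meets C8=C9.
- Forward order: decalin chain extension, butenolide carbinol, silicon tether, eight-membered ring closure, fluoride release. No carbocycle is built.
- Stereochemistry: C5 and C10 come from sclareolide, C16 (R) from the chiral allylborane, and the 13Z geometry from the ring size of the silacycle.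

Key step: step 9

Remark: labdane numbering is used (decalin C1–C10, chain C11–C16, hydroxymethyl on C13); "decalinyl" means (4aS,8aS)-2,5,5,8a-tetramethyl-3,4,4a,5,6,7,8,8a-octahydronaphthalen-1-yl, i.e. the C8=C9 ene unit bonded through C9; the lactol carbon of 14 is taken as an epimeric mixture that is erased in step 7.

**Route**

Step 1
Reactants: 1 (+)-sclareolide
Product: 2 methyl (5S,10S)-13,14,15,16-tetranorlabd-8-en-12-oate (methyl 2-decalinylacetate)
Conditions: conc. H2SO4, MeOH, reflux
Reagents that add atoms: methanol, CO
Why: Under Fischer esterification conditions the tertiary C8–O bond of the lactone ionises (E1 lactone opening–dehydration–esterification) and the alkene should settle at the most substituted, thermodynamically preferred C8=C9 position, while C5 and C10 are not touched.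

Step 2
Reactants: 2 methyl (5S,10S)-13,14,15,16-tetranorlabd-8-en-12-oate
Product: 3 (5S,10S)-13,14,15,16-tetranorlabd-8-en-12-ol (2-decalinylethanol)
Conditions: LiAlH4, Et2O, 0 °C; H2O, aq NaOH
Reagents that add atoms: none
Why: Lithium aluminium hydride reduction of the ester gives the primary homoallylic alcohol, and the isolated tetrasubstituted alkene is inert to hydride.

Step 3
Reactants: 3 (5S,10S)-13,14,15,16-tetranorlabd-8-en-12-ol
Product: 4 (5S,10S)-12-bromo-13,14,15,16-tetranorlabd-8-ene (2-decalinylethyl bromide)
Conditions: CBr4, PPh3, CH2Cl2, 0 °C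
Reagents that add atoms: carbon tetrabromide, BrC(Br)(Br)Br
Why: The Appel reaction converts the primary alcohol into the bromide by SN2 displacement of the oxyphosphonium group under neutral conditions that leave the hindered alkene alone.

Step 4
Reactants: 4 (5S,10S)-12-bromo-13,14,15,16-tetranorlabd-8-ene; 5 propargyl alcohol
Product: 9 2-methylidene-4-decalinylbutan-1-ol, via Grignard reagent 6 (not isolated), via chloromagnesium propargyl alkoxide 7 (not isolated), via alkenylmagnesium chelate 8 (not isolated)
Conditions: 4, Mg, Et2O, reflux; separately 5, MeMgCl (1.0 equiv), THF, 0 °C; combine (7 in slight excess), CuI (15 mol %), −10 °C → rt; aq NH4Cl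
Reagents that add atoms: none
Why: Copper-catalysed anti-carbomagnesiation of a propargylic magnesium alkoxide (Duboudin–Jousseaume reaction) places the primary alkyl group on the internal alkyne carbon through the five-membered oxamagnesacycle, and protonolysis should leave the 1,1-disubstituted alkene; the sacrificial methyl Grignard spares one equivalent of 6.

Step 5
Reactants: 10 furan-3-carbaldehyde
Product: 12 (1R)-1-(furan-3-yl)but-3-en-1-ol, via borinate ester 11 (not isolated)
Conditions: B-allyldiisopinocampheylborane of the (−)-α-pinene series (commercial pentane solution), Et2O, −78 °C; then 3 M NaOH, 30% H2O2, 0 °C → rt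
Reagents that add atoms: B-allyldiisopinocampheylborane from (−)-α-pinene, C=CCB([C@@H]1[C@@H](C)[C@@H]2C[C@H](C1)C2(C)C)[C@@H]1[C@@H](C)[C@@H]2C[C@H](C1)C2(C)C
Why: Brown allylboration proceeds through a chair Zimmerman–Traxler transition state in which the isopinocampheyl ligands of this reagent enantiomer direct allyl transfer to the Re face of the aromatic aldehyde, which should set C16 as R before alkaline peroxide cleaves the borinate.

Step 6
Reactants: 12 (1R)-1-(furan-3-yl)but-3-en-1-ol
Product: 14 5-hydroxy-4-[(1R)-1-hydroxybut-3-en-1-yl]furan-2(5H)-one (C5 epimers), via furan endoperoxide 13 (not isolated)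
Conditions: O2, rose bengal (cat.), i-Pr2NEt, CH2Cl2, visible light, −78 °C → rt
Reagents that add atoms: oxygen, O=O
Why: [4+2] addition of singlet oxygen to the furan, then base-induced fragmentation of the endoperoxide at the less hindered C–H remote from the substituent (Faulkner protocol, Kornblum–DeLaMare type), should give the 4-substituted 5-hydroxybutenolide regioselectively, while the monosubstituted alkene does not react with singlet oxygen and C16 is not involved.

Step 7
Reactants: 14 5-hydroxy-4-[(1R)-1-hydroxybut-3-en-1-yl]furan-2(5H)-one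
Product: 16 4-[(1R)-1-hydroxybut-3-en-1-yl]furan-2(5H)-one, via sodium hydroxy carboxylate 15 (not isolated)
Conditions: NaBH4, EtOH, 0 °C; then 1 M HCl to pH 2, rt
Reagents that add atoms: none
Why: Borohydride reduces the aldehyde of the ring-opened γ-hydroxybutenolide while the carboxylate is spared, and acidification should close the cis hydroxy acid to the β-substituted butenolide (reductive lactonisation) without touching C16.

Step 8
Reactants: 16 4-[(1R)-1-hydroxybut-3-en-1-yl]furan-2(5H)-one; 17 dichlorodiisopropylsilane; 9 2-methylidene-4-decalinylbutan-1-ol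
Product: 19 mixed diisopropylsilylene bis-ether in which silicon carries the C16 oxygen of 16 and the primary oxygen of 9 (16R), via chlorosilyl ether 18 (not isolated)
Conditions: 16, 17 (1.1 equiv), imidazole (3 equiv), CH2Cl2, 0 °C; then 9, DMAP (cat.), CH2Cl2–DMF, rt
Reagents that add atoms: none
Why: Stepwise silylation with a dialkyldichlorosilane should work because the secondary alcohol takes up only one Si–Cl bond of the hindered dichloride and the resulting monochlorosilane is then captured by the unhindered primary allylic alcohol, the weak amine base leaving the butenolide and C16 intact.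

Step 9
Reactants: 19 mixed diisopropylsilylene bis-ether
Product: 20 cyclic diisopropylsilylene ether of the target: eight-membered 2,2-diisopropyl-1,3-dioxa-2-silacyclooct-5-ene with Z ring alkene C13=C14, the 2-decalinylethyl group on C13 and the butenolide on C16 (16R)
Conditions: Grubbs II (10 mol %), 1,4-benzoquinone (20 mol %), toluene (2 mM), 80 °C, Ar sparge
Reagents that add atoms: none
Why: Ring-closing olefin metathesis by the Chauvin mechanism: the ruthenium alkylidene forms on the monosubstituted alkene of the C14–C15 arm, adds to the 1,1-disubstituted C13 alkene through a ruthenacyclobutane, and cycloreversion expels ethylene. The closest known reaction type is temporary silicon-tethered ring-closing metathesis of mixed dialkoxysilanes, which gives Z-trisubstituted alkenes in seven- and eight-membered dioxasilacycles. The single ring formed, the eight-membered dioxasilacycle, closes by intramolecular metathesis between the two tethered alkene termini, with C13=C14 endocyclic. No stereocentre is created; the Z geometry is enforced because an eight-membered ring cannot hold a trans alkene, so the CH2O carbon and C15 must end cis, and C16 is a spectator. The step needs chemoselectivity among four alkenes and cyclisation over oligomerisation: the tetrasubstituted C8=C9 and the electron-poor butenolide alkene are inert to the alkylidene, the isopropyl groups on silicon and high dilution favour closure, and benzoquinone suppresses hydride-induced alkene migration.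

Step 10
Reactants: 20 cyclic diisopropylsilylene ether
Product: 21 4-[(1R,3Z)-1-hydroxy-4-(hydroxymethyl)-6-decalinylhex-3-en-1-yl]furan-2(5H)-one (target)
Conditions: HF·pyridine, pyridine, THF, 0 °C → rt
Reagents that add atoms: none
Why: Fluoride-mediated cleavage of the dialkoxysilane (Si–O to Si–F exchange) with buffered HF–pyridine should free both hydroxyls without base, so the base-labile C16–H next to the butenolide, the Z alkene and the C8=C9 alkene are unaffected.

**Compound list**
1 | (+)-sclareolide | C[C@@]12CC[C@H]3C(C)(C)CCC[C@]3(C)[C@H]1CC(=O)O2 | starting material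
2 | methyl (5S,10S)-13,14,15,16-tetranorlabd-8-en-12-oate | CC1=C(CC(=O)OC)[C@@]2(C)CCCC(C)(C)[C@@H]2CC1 | intermediate
3 | (5S,10S)-13,14,15,16-tetranorlabd-8-en-12-ol | CC1=C(CCO)[C@@]2(C)CCCC(C)(C)[C@@H]2CC1 | intermediate
4 | (5S,10S)-12-bromo-13,14,15,16-tetranorlabd-8-ene | CC1=C(CCBr)[C@@]2(C)CCCC(C)(C)[C@@H]2CC1 | intermediate
5 | propargyl alcohol | C#CCO | starting material
6 | 2-decalinylethylmagnesium bromide | CC1=C(CC[Mg]Br)[C@@]2(C)CCCC(C)(C)[C@@H]2CC1 | intermediate (not isolated)
7 | chloromagnesium prop-2-yn-1-olate | C#CCO[Mg]Cl | intermediate (not isolated)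
8 | 4-(2-decalinylethyl)-2,5-dihydro-1,2-oxamagnesole (alkenylmagnesium chelate) | CC1=C(CCC2=C[Mg]OC2)[C@@]2(C)CCCC(C)(C)[C@@H]2CC1 | intermediate (not isolated)
9 | 2-methylidene-4-decalinylbutan-1-ol | CC1=C(CCC(=C)CO)[C@@]2(C)CCCC(C)(C)[C@@H]2CC1 | intermediate
10 | furan-3-carbaldehyde | O=Cc1ccoc1 | starting material
11 | (1R)-1-(furan-3-yl)but-3-en-1-yl diisopinocampheylborinate | C=CC[C@@H](OB([C@@H]1[C@@H](C)[C@@H]2C[C@H](C1)C2(C)C)[C@@H]1[C@@H](C)[C@@H]2C[C@H](C1)C2(C)C)c1ccoc1 | intermediate (not isolated)
12 | (1R)-1-(furan-3-yl)but-3-en-1-ol | C=CC[C@@H](O)c1ccoc1 | intermediate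
13 | 5-[(1R)-1-hydroxybut-3-en-1-yl]-2,3,7-trioxabicyclo[2.2.1]hept-5-ene | C=CC[C@@H](O)C1=CC2OOC1O2 | intermediate (not isolated)
14 | 5-hydroxy-4-[(1R)-1-hydroxybut-3-en-1-yl]furan-2(5H)-one (C5 epimers) | C=CC[C@@H](O)C1=CC(=O)OC1O | intermediate
15 | sodium (2E,4R)-4-hydroxy-3-(hydroxymethyl)hepta-2,6-dienoate | C=CC[C@@H](O)/C(CO)=C/C(=O)[O-].[Na+] | intermediate (not isolated)
16 | 4-[(1R)-1-hydroxybut-3-en-1-yl]furan-2(5H)-one | C=CC[C@@H](O)C1=CC(=O)OC1 | intermediate
17 | dichlorodiisopropylsilane | CC(C)[Si](Cl)(Cl)C(C)C | starting material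
18 | chloro(diisopropyl)silyl ether of 16 | C=CC[C@@H](O[Si](Cl)(C(C)C)C(C)C)C1=CC(=O)OC1 | intermediate (not isolated)
19 | mixed diisopropylsilylene bis-ether of 9 and 16 | CC1=C(CCC(=C)CO[Si](C(C)C)(C(C)C)O[C@H](CC=C)C2=CC(=O)OC2)[C@@]2(C)CCCC(C)(C)[C@@H]2CC1 | intermediate
20 | cyclic diisopropylsilylene ether of the target (Z ring alkene, 16R) | CC1=C(CC/C2=C/C[C@H](C3=CC(=O)OC3)O[Si](C(C)C)(C(C)C)OC2)[C@@]2(C)CCCC(C)(C)[C@@H]2CC1 | intermediate
21 | 4-[(1R,3Z)-1-hydroxy-4-(hydroxymethyl)-6-decalinylhex-3-en-1-yl]furan-2(5H)-one | CC1=C(CC/C(=C/C[C@@H](O)C2=CC(=O)OC2)CO)[C@@]2(C)CCCC(C)(C)[C@@H]2CC1 | target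

**Step count**
Total: 10 steps. Longest linear sequence: 7 steps (steps 1, 2, 3, 4, 8, 9, 10); the butenolide branch (steps 5–7) joins at step 8.

**Steps most likely to fail**

Step 9. Closure onto the hindered 1,1-disubstituted alkene may be outrun by intermolecular metathesis of the homoallyl terminus (oligomerisation), or ruthenium hydride species may migrate the terminal alkene before closure. The fallback swaps the silicon tether for an ester tether and a six-membered ring; it sets out from 9 and 12 and rejoins at 21.
- Oxidation of 9 with MnO2 would give the enal 2-methylidene-4-decalinylbutanal F1, and Pinnick oxidation (NaClO2, NaH2PO4, 2-methyl-2-butene) the acid 2-methylidene-4-decalinylbutanoic acid F2.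
- Esterification with the furyl carbinol 12 (DCC, DMAP) would give the acrylate ester F3.
- Ring-closing metathesis of this α-substituted acrylate (Grubbs II, CH2Cl2, 40 °C) should close the (6R)-3-(2-decalinylethyl)-6-(furan-3-yl)-5,6-dihydro-2H-pyran-2-one F4, whose ring again forces C15 cis to the carbon that becomes the hydroxymethyl group.
- DIBAL-H reduction would open the lactone to the (1R,3Z)-furyl diol F5.
- Low-temperature photo-oxygenation (O2, rose bengal, i-Pr2NEt, −78 °C) would give the 5-hydroxybutenolide F6, and NaBH4 reduction with acidic work-up would give 21.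
- The price is that singlet oxygen must then distinguish the furan from the hindered C8=C9 alkene, which is why the silicon route is preferred.

Step 4. Carbometallation with a β-branched primary alkyl Grignard reagent may be sluggish, and Wurtz coupling during Grignard formation or deprotonation of the alkyne C–H may consume material. The fallback replaces the carbomagnesiation by an sp3–sp2 cross-coupling; it sets out from 4 and rejoins at 9.
- Zinc insertion (Zn dust, LiCl, THF, 50 °C) would give 2-decalinylethylzinc bromide F7.
- Negishi coupling with tert-butyl[(2-bromoprop-2-en-1-yl)oxy]dimethylsilane (Pd(dppf)Cl2, THF, 50 °C) would give the tert-butyldimethylsilyl ether of 9 F8.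
- Bu4NF in THF would release 9.

Step 1. The E1 elimination may stop at a mixture of alkene regioisomers (C7=C8 and C8=C17 beside C8=C9) that is hard to separate, and the C8 cation may undergo hydride or methyl shifts. The fallback fixes the alkene position by a reductive allylic transposition instead of thermodynamic control; it sets out from 1 and rejoins at 3.
- Selenation of the lactone enolate (LDA, PhSeBr, THF, −78 °C) would give 11-(phenylselanyl)sclareolide F9.
- Oxidation with H2O2 and syn-elimination would give the C9=C11 butenolide 9(11)-dehydrosclareolide F10.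
- SmI2 (THF, t-BuOH) would cleave the allylic C8–O bond reductively, and α-protonation of the dienolate should leave (5S,10S)-13,14,15,16-tetranorlabd-8-en-12-oic acid F11 with the alkene at C8=C9 only.
- LiAlH4 would reduce it to 3.

Further compounds
F1 | step 9 | 2-methylidene-4-decalinylbutanal | CC1=C(CCC(=C)C=O)[C@@]2(C)CCCC(C)(C)[C@@H]2CC1
F2 | step 9 | 2-methylidene-4-decalinylbutanoic acid | CC1=C(CCC(=C)C(=O)O)[C@@]2(C)CCCC(C)(C)[C@@H]2CC1
F3 | step 9 | (1R)-1-(furan-3-yl)but-3-en-1-yl 2-methylidene-4-decalinylbutanoate | CC1=C(CCC(=C)C(=O)O[C@H](CC=C)c2ccoc2)[C@@]2(C)CCCC(C)(C)[C@@H]2CC1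
F4 | step 9 | (6R)-3-(2-decalinylethyl)-6-(furan-3-yl)-5,6-dihydro-2H-pyran-2-one | CC1=C(CCC2=CC[C@H](c3ccoc3)OC2=O)[C@@]2(C)CCCC(C)(C)[C@@H]2CC1
F5 | step 9 | (1R,3Z)-1-(furan-3-yl)-4-(hydroxymethyl)-6-decalinylhex-3-en-1-ol | CC1=C(CC/C(=C/C[C@@H](O)c2ccoc2)CO)[C@@]2(C)CCCC(C)(C)[C@@H]2CC1
F6 | step 9 | 5-hydroxy-4-[(1R,3Z)-1-hydroxy-4-(hydroxymethyl)-6-decalinylhex-3-en-1-yl]furan-2(5H)-one (C5 epimers) | CC1=C(CC/C(=C/C[C@@H](O)C2=CC(=O)OC2O)CO)[C@@]2(C)CCCC(C)(C)[C@@H]2CC1
F7 | step 4 | 2-decalinylethylzinc bromide | CC1=C(CC[Zn]Br)[C@@]2(C)CCCC(C)(C)[C@@H]2CC1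
F8 | step 4 | tert-butyldimethylsilyl ether of 9 | CC1=C(CCC(=C)CO[Si](C)(C)C(C)(C)C)[C@@]2(C)CCCC(C)(C)[C@@H]2CC1
F9 | step 1 | 11-(phenylselanyl)sclareolide | C[C@@]12CC[C@H]3C(C)(C)CCC[C@]3(C)[C@H]1C([Se]c1ccccc1)C(=O)O2
F10 | step 1 | 9(11)-dehydrosclareolide | C[C@@]12CC[C@H]3C(C)(C)CCC[C@]3(C)C1=CC(=O)O2
F11 | step 1 | (5S,10S)-13,14,15,16-tetranorlabd-8-en-12-oic acid | CC1=C(CC(=O)O)[C@@]2(C)CCCC(C)(C)[C@@H]2CC1
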